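Retrosynthesis: the target, (−)-epigallocatechin 3-O-gallate-(4β→8)-(−)-epigallocatechin, is cut at the interflavan C4–C8 bond (upper C4 cation, lower ring A C8 nucleophile) and at the galloyl ester, so that both flavan units fall back on one monomer, penta-O-benzyl-(−)-epigallocatechin.
In the monomer the C3 hydroxyl is traced to the 3-ketone and on to the C3=C4 alkene of a flav-3-ene; ring C is then cut at C3–C4 (ring-closing metathesis) and at O1–C2 (allylic etherification), giving a ring A vinylphenol and a ring B cinnamyl carbonate.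
Forward: rings A and B are joined through O1–C2, ring C is closed at C3–C4, C3 is oxygenated and inverted; part of the monomer is activated at C4 and galloylated, coupled with the rest (C4–C8), and the thirteen benzyl ethers are removed last.
Enabling feature: C3 and C4 of ring C carry only hydrogen besides the C3 oxygen, C4 sits on C4a next to the O1-bearing C8a of ring A, and C3 sits on the O1-bearing C2; a vinyl group on C4a and one on C2 of an aryl allyl ether are therefore held by the C4a–C8a–O1–C2 arc in place for a six-membered ring closure.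
Stereochemistry: C2 from ligand control in the iridium-catalysed allylic etherification; C3 from hydride delivery to the 3-ketone anti to the 2-aryl group (2,3-cis); upper C4 from attack of C8 anti to the 3-O-galloyl and 2-aryl groups (3,4-trans, 4β).
Key step: step 7

Assumption: 3,4,5-tris(benzyloxy)benzaldehyde, 3,5-bis(benzyloxy)phenol and 3,4,5-tris(benzyloxy)benzoic acid are taken as catalogue compounds.

Step 1
Reactants: 1 3,4,5-tris(benzyloxy)benzaldehyde
Product: 2 ethyl (E)-3-[3,4,5-tris(benzyloxy)phenyl]prop-2-enoate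
Conditions: Ph3P=CHCO2Et (1.2 equiv), toluene, 90 °C
Reagents that add atoms: (carbethoxymethylene)triphenylphosphorane, CCOC(=O)C=P(c1ccccc1)(c1ccccc1)c1ccccc1
Why: A Wittig olefination with an ester-stabilised ylide should convert the aryl aldehyde into the enoate with the E geometry that such ylides normally give.

Step 2
Reactants: 2 ethyl (E)-3-[3,4,5-tris(benzyloxy)phenyl]prop-2-enoate
Product: 3 (E)-3-[3,4,5-tris(benzyloxy)phenyl]prop-2-en-1-ol
Conditions: i-Bu2AlH (2.5 equiv), CH2Cl2, −78 to 0 °C; aqueous potassium sodium tartrate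
Reagents that add atoms: none
Why: The 1,2-reduction of an α,β-unsaturated ester by a dialkylaluminium hydride should give the allylic alcohol without touching the alkene or the benzyl ethers.

Step 3
Reactants: 3 (E)-3-[3,4,5-tris(benzyloxy)phenyl]prop-2-en-1-ol
Product: 4 methyl (E)-3-[3,4,5-tris(benzyloxy)phenyl]prop-2-en-1-yl carbonate
Conditions: ClCO2Me (1.5 equiv), pyridine (2 equiv), CH2Cl2, 0 °C
Reagents that add atoms: methyl chloroformate, COC(=O)Cl
Why: O-Acylation of the primary allylic alcohol gives the linear carbonate, the standard leaving group for iridium-catalysed allylic substitution.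

Step 4
Reactants: 5 3,5-bis(benzyloxy)phenol
Product: 6 2,4-bis(benzyloxy)-6-hydroxybenzaldehyde
Conditions: (CH2O)n (6 equiv), MgCl2 (1.5 equiv), Et3N (3.75 equiv), MeCN, reflux; 1 M HCl
Reagents that add atoms: formaldehyde (as paraformaldehyde), C=O
Why: In the magnesium-mediated ortho-formylation of phenols (Casnati–Skattebøl reaction) the magnesium phenoxide delivers formaldehyde only to an ortho carbon (the two are equivalent here) and a second formaldehyde accepts hydride, so the para position should stay free.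

Step 5
Reactants: 6 2,4-bis(benzyloxy)-6-hydroxybenzaldehyde
Product: 7 3,5-bis(benzyloxy)-2-ethenylphenol
Conditions: Ph3PCH3Br (2.6 equiv), KOt-Bu (2.5 equiv), THF, 0 °C to rt; aqueous NH4Cl; used without storage
Reagents that add atoms: methyltriphenylphosphonium bromide, C[P+](c1ccccc1)(c1ccccc1)c1ccccc1.[Br-]
Why: Wittig methylenation with excess ylide tolerates the free phenol as its phenoxide, as is usual for salicylaldehydes, and should give the 2-vinylphenol.

Step 6
Reactants: 7 3,5-bis(benzyloxy)-2-ethenylphenol; 4 methyl (E)-3-[3,4,5-tris(benzyloxy)phenyl]prop-2-en-1-yl carbonate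
Product: 9 (S)-1,5-bis(benzyloxy)-2-ethenyl-3-({1-[3,4,5-tris(benzyloxy)phenyl]prop-2-en-1-yl}oxy)benzene, via lithium phenoxide 8 (not isolated)
Conditions: LiN(SiMe3)2 (1.0 equiv), THF, 0 °C; then 4 (1.2 equiv), [Ir(cod)Cl]2 (2 mol%), (Sa,Sc,Sc)-O,O'-(1,1'-binaphthalene-2,2'-diyl) N,N-bis(1-phenylethyl)phosphoramidite (4 mol%, pre-activated with n-PrNH2), THF, 25–40 °C
Reagents that add atoms: lithium bis(trimethylsilyl)amide, [Li+].C[Si](C)(C)[N-][Si](C)(C)C (supplies only the lithium of intermediate 8)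
Why: In this iridium-catalysed asymmetric allylic etherification the cyclometallated iridium phosphoramidite ionises the linear carbonate and the phenoxide attacks the aryl-substituted allyl terminus (branched ether), the ligand fixing the face so that the (S)-ether, the future 2R centre, should form, the sense being assigned by analogy with cinnamyl carbonates and reversible with the mirror-image ligand.

Step 7
Reactants: 9 (S)-1,5-bis(benzyloxy)-2-ethenyl-3-({1-[3,4,5-tris(benzyloxy)phenyl]prop-2-en-1-yl}oxy)benzene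
Product: 10 (S)-5,7-bis(benzyloxy)-2-[3,4,5-tris(benzyloxy)phenyl]-2H-chromene
Conditions: second-generation Grubbs catalyst RuCl2(=CHPh)(H2IMes)(PCy3) (5 mol%), 1,4-benzoquinone (10 mol%), CH2Cl2 (0.01 M), 40 °C, dark
Reagents that add atoms: none
Why: Ring-closing olefin metathesis by the metallacyclobutane mechanism: the ruthenium benzylidene first exchanges onto the unhindered vinyl group on C2, the new alkylidene adds in [2+2] fashion to the vinyl group on C4a of ring A, and cycloreversion releases ethene and leaves the C3=C4 double bond. The closest known reaction type is the ring-closing metathesis of allyl 2-vinylphenyl ethers to 2H-chromenes. The six-membered ring C (O1, C2, C3, C4, C4a, C8a) is closed by this intramolecular cycloaddition and cycloreversion with both alkene carbons ending inside the ring (a formal 6-endo closure), the Z geometry being the only one the ring allows. No stereocentre is created, and C2, set in step 6, takes no part in the bond changes and is carried through unchanged. The step needs ring closure to win over cross-metathesis and must avoid ruthenium hydride double-bond migration and electrocyclic opening of the product, either of which would erase C2: the ortho placing of O1 and the vinyl group on ring A gives a high effective molarity, dilution disfavours dimers, benzoquinone scavenges hydrides, and mild temperature with exclusion of light keeps the 2H-chromene closed. The C3=C4 alkene so formed is polarised by ring A, which is what lets step 8 place oxygen on C3 alone.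

Step 8
Reactants: 10 (S)-5,7-bis(benzyloxy)-2-[3,4,5-tris(benzyloxy)phenyl]-2H-chromene
Product: 12 (2R,3S)-5,7-bis(benzyloxy)-2-[3,4,5-tris(benzyloxy)phenyl]chroman-3-ol, via 3-borylflavan 11 (not isolated)
Conditions: BH3·THF (2 equiv), THF, 0 °C to rt; then 3 M NaOH, 30% H2O2, 0 °C
Reagents that add atoms: hydrogen peroxide, OO (hydroxyl oxygen of 12); borane (as BH3·THF), B (boron of 11)
Why: Hydroboration–oxidation should place boron on C3 (hydrogen goes to the benzylic C4 next to electron-rich ring A) from the face anti to the 2-aryl group, and oxidation with retention gives the 2,3-trans alcohol, any cis isomer being harmless because steps 9 and 10 reset C3.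

Step 9
Reactants: 12 (2R,3S)-5,7-bis(benzyloxy)-2-[3,4,5-tris(benzyloxy)phenyl]chroman-3-ol
Product: 13 (R)-5,7-bis(benzyloxy)-2-[3,4,5-tris(benzyloxy)phenyl]chroman-3-one
Conditions: Dess–Martin periodinane (1.5 equiv), water-saturated CH2Cl2, rt
Reagents that add atoms: none
Why: Dess–Martin oxidation works near neutrality, so the secondary alcohol should become the ketone without enolisation at the labile C2, as is established for benzylated flavan-3-ols.

Step 10
Reactants: 13 (R)-5,7-bis(benzyloxy)-2-[3,4,5-tris(benzyloxy)phenyl]chroman-3-one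
Product: 14 (2R,3R)-5,7-bis(benzyloxy)-2-[3,4,5-tris(benzyloxy)phenyl]chroman-3-ol (penta-O-benzyl-(−)-epigallocatechin)
Conditions: LiBH(s-Bu)3 (1.5 equiv), LiBr (3 equiv), THF, −78 °C; aqueous NaOH
Reagents that add atoms: none
Why: Substrate-controlled reduction with a bulky trialkylborohydride should deliver hydride to the ketone face opposite the 2-aryl group and so give the 2,3-cis (3R) alcohol.

Step 11
Reactants: 14 (2R,3R)-5,7-bis(benzyloxy)-2-[3,4,5-tris(benzyloxy)phenyl]chroman-3-ol
Product: 15 (2R,3R,4S)-5,7-bis(benzyloxy)-4-(2-ethoxyethoxy)-2-[3,4,5-tris(benzyloxy)phenyl]chroman-3-ol (4β ether, 3,4-trans)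
Conditions: DDQ (2.0 equiv), EtOCH2CH2OH (5 equiv), CH2Cl2, rt
Reagents that add atoms: 2-ethoxyethanol, CCOCCO
Why: Benzylic oxidation by DDQ removes hydride from C4, which is activated by the 5-O, 7-O and O1 donors of ring A, and the alcohol should trap the resulting quinone methide cation from the β face, anti to the substituents on C2 and C3.

Step 12
Reactants: 15 (2R,3R,4S)-5,7-bis(benzyloxy)-4-(2-ethoxyethoxy)-2-[3,4,5-tris(benzyloxy)phenyl]chroman-3-ol; 16 3,4,5-tris(benzyloxy)benzoic acid
Product: 17 (2R,3R,4S)-5,7-bis(benzyloxy)-4-(2-ethoxyethoxy)-2-[3,4,5-tris(benzyloxy)phenyl]chroman-3-yl 3,4,5-tris(benzyloxy)benzoate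
Conditions: DCC (2 equiv), DMAP (0.5 equiv), CH2Cl2, rt
Reagents that add atoms: none
Why: Steglich esterification acylates the only free hydroxyl (3-OH) under mildly basic conditions that should leave the acid-labile C4 ether intact.

Step 13
Reactants: 17 (2R,3R,4S)-5,7-bis(benzyloxy)-4-(2-ethoxyethoxy)-2-[3,4,5-tris(benzyloxy)phenyl]chroman-3-yl 3,4,5-tris(benzyloxy)benzoate; 14 (2R,3R)-5,7-bis(benzyloxy)-2-[3,4,5-tris(benzyloxy)phenyl]chroman-3-ol (3 equiv, excess recovered)
Product: 18 (2R,3R,4R)-5,7-bis(benzyloxy)-4-{(2R,3R)-5,7-bis(benzyloxy)-3-hydroxy-2-[3,4,5-tris(benzyloxy)phenyl]chroman-8-yl}-2-[3,4,5-tris(benzyloxy)phenyl]chroman-3-yl 3,4,5-tris(benzyloxy)benzoate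
Conditions: Me3SiOTf (0.2 equiv), CH2Cl2, −78 °C; aqueous NaHCO3
Reagents that add atoms: none
Why: In this Lewis acid-promoted Friedel–Crafts-type condensation the C4 ether ionises to a cation stabilised by ring A, and C8 of 14 (the most nucleophilic ring A carbon, between O1 and the 7-benzyloxy group) should attack from the β face, anti to the participating 3-O-galloyl group and the 2-aryl group, giving the 4β (4R) linkage while the excess of 14 suppresses chain growth.

Step 14
Reactants: 18 (2R,3R,4R)-5,7-bis(benzyloxy)-4-{(2R,3R)-5,7-bis(benzyloxy)-3-hydroxy-2-[3,4,5-tris(benzyloxy)phenyl]chroman-8-yl}-2-[3,4,5-tris(benzyloxy)phenyl]chroman-3-yl 3,4,5-tris(benzyloxy)benzoate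
Product: 19 (−)-epigallocatechin 3-O-gallate-(4β→8)-(−)-epigallocatechin
Conditions: H2 (1 atm), Pd(OH)2 on carbon, THF/MeOH/H2O, rt; filtration under argon, lyophilisation
Reagents that add atoms: none
Why: Catalytic hydrogenolysis should cleave all thirteen benzyl ethers under neutral conditions that leave the gallate ester, the C2–O1 bonds and the C4–C8 bond untouched, as is usual in the last step of galloylated proanthocyanidin syntheses.

Compound list
1 | 3,4,5-tris(benzyloxy)benzaldehyde | O=Cc1cc(OCc2ccccc2)c(OCc2ccccc2)c(OCc2ccccc2)c1 | starting material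
2 | ethyl (E)-3-[3,4,5-tris(benzyloxy)phenyl]prop-2-enoate | CCOC(=O)/C=C/c1cc(OCc2ccccc2)c(OCc2ccccc2)c(OCc2ccccc2)c1 | intermediate
3 | (E)-3-[3,4,5-tris(benzyloxy)phenyl]prop-2-en-1-ol | OC/C=C/c1cc(OCc2ccccc2)c(OCc2ccccc2)c(OCc2ccccc2)c1 | intermediate
4 | methyl (E)-3-[3,4,5-tris(benzyloxy)phenyl]prop-2-en-1-yl carbonate | COC(=O)OC/C=C/c1cc(OCc2ccccc2)c(OCc2ccccc2)c(OCc2ccccc2)c1 | intermediate
5 | 3,5-bis(benzyloxy)phenol | Oc1cc(OCc2ccccc2)cc(OCc2ccccc2)c1 | starting material
6 | 2,4-bis(benzyloxy)-6-hydroxybenzaldehyde | O=Cc1c(O)cc(OCc2ccccc2)cc1OCc1ccccc1 | intermediate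
7 | 3,5-bis(benzyloxy)-2-ethenylphenol | C=Cc1c(O)cc(OCc2ccccc2)cc1OCc1ccccc1 | intermediate
8 | lithium 3,5-bis(benzyloxy)-2-ethenylphenoxide | C=Cc1c([O-])cc(OCc2ccccc2)cc1OCc1ccccc1.[Li+] | intermediate (not isolated)
9 | (S)-1,5-bis(benzyloxy)-2-ethenyl-3-({1-[3,4,5-tris(benzyloxy)phenyl]prop-2-en-1-yl}oxy)benzene | C=Cc1c(OCc2ccccc2)cc(OCc2ccccc2)cc1O[C@H](c1cc(OCc2ccccc2)c(OCc2ccccc2)c(OCc2ccccc2)c1)C=C | intermediate
10 | (S)-5,7-bis(benzyloxy)-2-[3,4,5-tris(benzyloxy)phenyl]-2H-chromene (penta-O-benzyl flav-3-ene) | C(c1ccccc1)Oc1cc(OCc2ccccc2)c2c(c1)O[C@H](c1cc(OCc3ccccc3)c(OCc3ccccc3)c(OCc3ccccc3)c1)C=C2 | intermediate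
11 | {(2S,3S)-5,7-bis(benzyloxy)-2-[3,4,5-tris(benzyloxy)phenyl]chroman-3-yl}borane (2,3-trans, boron anti to the 2-aryl group) | C(c1ccccc1)Oc1cc(OCc2ccccc2)c2c(c1)O[C@H](c1cc(OCc3ccccc3)c(OCc3ccccc3)c(OCc3ccccc3)c1)[C@@H](B)C2 | intermediate (not isolated)
12 | (2R,3S)-5,7-bis(benzyloxy)-2-[3,4,5-tris(benzyloxy)phenyl]chroman-3-ol (2,3-trans) | C(c1ccccc1)Oc1cc(OCc2ccccc2)c2c(c1)O[C@H](c1cc(OCc3ccccc3)c(OCc3ccccc3)c(OCc3ccccc3)c1)[C@@H](O)C2 | intermediate
13 | (R)-5,7-bis(benzyloxy)-2-[3,4,5-tris(benzyloxy)phenyl]chroman-3-one | C(c1ccccc1)Oc1cc(OCc2ccccc2)c2c(c1)O[C@H](c1cc(OCc3ccccc3)c(OCc3ccccc3)c(OCc3ccccc3)c1)C(=O)C2 | intermediate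
14 | (2R,3R)-5,7-bis(benzyloxy)-2-[3,4,5-tris(benzyloxy)phenyl]chroman-3-ol (penta-O-benzyl-(−)-epigallocatechin, 2,3-cis) | C(c1ccccc1)Oc1cc(OCc2ccccc2)c2c(c1)O[C@H](c1cc(OCc3ccccc3)c(OCc3ccccc3)c(OCc3ccccc3)c1)[C@H](O)C2 | intermediate
15 | (2R,3R,4S)-5,7-bis(benzyloxy)-4-(2-ethoxyethoxy)-2-[3,4,5-tris(benzyloxy)phenyl]chroman-3-ol (4β ether) | O[C@@H]1[C@@H](OCCOCC)c2c(OCc3ccccc3)cc(OCc3ccccc3)cc2O[C@@H]1c1cc(OCc2ccccc2)c(OCc2ccccc2)c(OCc2ccccc2)c1 | intermediate
16 | 3,4,5-tris(benzyloxy)benzoic acid | O=C(O)c1cc(OCc2ccccc2)c(OCc2ccccc2)c(OCc2ccccc2)c1 | starting material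
17 | (2R,3R,4S)-5,7-bis(benzyloxy)-4-(2-ethoxyethoxy)-2-[3,4,5-tris(benzyloxy)phenyl]chroman-3-yl 3,4,5-tris(benzyloxy)benzoate | O=C(O[C@@H]1[C@@H](OCCOCC)c2c(OCc3ccccc3)cc(OCc3ccccc3)cc2O[C@@H]1c1cc(OCc2ccccc2)c(OCc2ccccc2)c(OCc2ccccc2)c1)c1cc(OCc2ccccc2)c(OCc2ccccc2)c(OCc2ccccc2)c1 | intermediate
18 | (2R,3R,4R)-5,7-bis(benzyloxy)-4-{(2R,3R)-5,7-bis(benzyloxy)-3-hydroxy-2-[3,4,5-tris(benzyloxy)phenyl]chroman-8-yl}-2-[3,4,5-tris(benzyloxy)phenyl]chroman-3-yl 3,4,5-tris(benzyloxy)benzoate (trideca-O-benzyl target) | O=C(O[C@@H]1[C@@H](c2c(OCc4ccccc4)cc(OCc4ccccc4)c3c2O[C@H](c2cc(OCc4ccccc4)c(OCc4ccccc4)c(OCc4ccccc4)c2)[C@H](O)C3)c2c(OCc3ccccc3)cc(OCc3ccccc3)cc2O[C@@H]1c1cc(OCc2ccccc2)c(OCc2ccccc2)c(OCc2ccccc2)c1)c1cc(OCc2ccccc2)c(OCc2ccccc2)c(OCc2ccccc2)c1 | intermediate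
19 | (2R,3R,4R)-5,7-dihydroxy-4-[(2R,3R)-3,5,7-trihydroxy-2-(3,4,5-trihydroxyphenyl)chroman-8-yl]-2-(3,4,5-trihydroxyphenyl)chroman-3-yl 3,4,5-trihydroxybenzoate | O=C(O[C@@H]1[C@@H](c2c(O)cc(O)c3c2O[C@H](c2cc(O)c(O)c(O)c2)[C@H](O)C3)c2c(O)cc(O)cc2O[C@@H]1c1cc(O)c(O)c(O)c1)c1cc(O)c(O)c(O)c1 | target

Total step count: 14. Longest linear sequence: 12 steps (1, 2, 3, 6, 7, 8, 9, 10, 11, 12, 13, 14).

Steps most likely to fail

Most at risk is step 6. The hindered, ortho-substituted phenoxide may attack the allyl complex slowly while the electron-rich product ether ionises again on the catalyst, so that enantiomeric purity and the branched preference erode with time. The fallback moves the stereochemical decision from the ether to the ketone. Material of insufficient enantiomeric purity is carried through steps 7 to 9 unchanged. Setting out from ketone 13, step 10 is then replaced by an asymmetric transfer hydrogenation with dynamic kinetic resolution (RuCl(p-cymene)(TsDPEN), HCO2H/Et3N, CH2Cl2, rt). The ligand enantiomer that gives the 3R alcohol is fixed in a trial with both. C2 of 13 is benzylic, oxygen-bearing and α to the ketone, so it should epimerise through the enol while the catalyst reduces one enantiomer to the cis alcohol. The route is rejoined at 14, and no new compound is made (entry F0).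

Second is step 7. Ruthenium hydrides formed from the catalyst may move the allylic double bond of 9 into conjugation with O1, which destroys the diene and C2, and the doubly ortho-substituted, electron-rich styrene may engage the alkylidene too slowly. The fallback forms the same C3–C4 bond by reductive carbonyl coupling instead of metathesis. Setting out from 9, both vinyl groups are cleaved (OsO4 cat., NaIO4, 2,6-lutidine, dioxane/H2O) to the (R)-dialdehyde F1. SmI2 in THF/t-BuOH at −78 °C should reduce the aromatic aldehyde to its ketyl, which adds to the neighbouring aliphatic aldehyde in a pinacol cyclisation and gives the flavan-3,4-diol F2. Ionic reduction of the benzylic C4 hydroxyl (Et3SiH, BF3·OEt2, CH2Cl2, −78 °C) then gives the flavan-3-ol 12, where the route is rejoined. The configuration at C3 is of no consequence, because steps 9 and 10 reset it.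

Third is step 13. The C4 cation from 17 may be captured by C8 or C6 of a second molecule of 17 (chain growth) or by C6 of 14, and facial control may be incomplete. The fallback blocks the nucleophilic position of the electrophile. Setting out from 15, bromination with N-bromosuccinimide (CH2Cl2, −10 °C) gives the 8-bromo ether F3. Esterification with 16 as in step 12 gives the 8-bromo gallate F4. Me3SiOTf-promoted coupling with only a slight excess of 14 gives the 8-bromo dimer F5, which can no longer extend the chain. Hydrogenolysis over Pd(OH)2 on carbon in the presence of Et3N removes bromine together with the benzyl groups and rejoins the route at 19.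

Further compounds
F0 | step 6 | none | none
F1 | step 7 | (R)-2,4-bis(benzyloxy)-6-({2-oxo-1-[3,4,5-tris(benzyloxy)phenyl]ethyl}oxy)benzaldehyde | O=Cc1c(OCc2ccccc2)cc(OCc2ccccc2)cc1O[C@H](c1cc(OCc2ccccc2)c(OCc2ccccc2)c(OCc2ccccc2)c1)C=O
F2 | step 7 | (2R,3S,4S)-5,7-bis(benzyloxy)-2-[3,4,5-tris(benzyloxy)phenyl]chromane-3,4-diol (expected major isomer; C3 and C4 configuration immaterial) | C(c1ccccc1)Oc1cc(OCc2ccccc2)c2c(c1)O[C@H](c1cc(OCc3ccccc3)c(OCc3ccccc3)c(OCc3ccccc3)c1)[C@@H](O)[C@H]2O
F3 | step 13 | 8-bromo derivative of 15 | O[C@@H]1[C@@H](OCCOCC)c2c(OCc3ccccc3)cc(OCc3ccccc3)c(Br)c2O[C@@H]1c1cc(OCc2ccccc2)c(OCc2ccccc2)c(OCc2ccccc2)c1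
F4 | step 13 | 8-bromo derivative of 17 | O=C(O[C@@H]1[C@@H](OCCOCC)c2c(OCc3ccccc3)cc(OCc3ccccc3)c(Br)c2O[C@@H]1c1cc(OCc2ccccc2)c(OCc2ccccc2)c(OCc2ccccc2)c1)c1cc(OCc2ccccc2)c(OCc2ccccc2)c(OCc2ccccc2)c1
F5 | step 13 | 8-bromo derivative of 18 (bromine on C8 of the galloylated unit, configuration as in 18) | O=C(O[C@@H]1[C@@H](c2c(OCc4ccccc4)cc(OCc4ccccc4)c3c2O[C@H](c2cc(OCc4ccccc4)c(OCc4ccccc4)c(OCc4ccccc4)c2)[C@H](O)C3)c2c(OCc3ccccc3)cc(OCc3ccccc3)c(Br)c2O[C@@H]1c1cc(OCc2ccccc2)c(OCc2ccccc2)c(OCc2ccccc2)c1)c1cc(OCc2ccccc2)c(OCc2ccccc2)c(OCc2ccccc2)c1
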